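The ten-membered carbocycle (C1–C10, germacrane numbering) is disconnected at its only alkene, the C1=C10 enoate. Ring-closing metathesis of an acyclic triene that already holds the cis-fused C6/C7 α-methylene lactone and the cis C4–C5 epoxide joins a terminal vinyl group (C1) to a 2-substituted acrylate (C10) and closes the last ring in one operation. It exploits the ring-cis, tiglate-type geometry of C1=C10, which both ring strain and enoate thermodynamics favour. The precursor's C6–C8 stereotriad comes from a D-glucose-derived 3-C-branched furanose; C9 is set by chelation-controlled ethynylation and C4/C5 by Z-selective iodo-olefination, Negishi coupling and Shi epoxidation.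

Key step: step 15

Remark: atom labels C1–C15 are the germacrane numbering of the target; compound 1 is assumed to be bought (otherwise one oxidation from diacetone-D-glucose) and dried azeotropically because it is sold as the hydrate; compounds 4–15 are carried as mixtures of epimers at C11.

Step 1
Reactants: 1 1,2:5,6-di-O-isopropylidene-α-D-ribo-hexofuranos-3-ulose
Product: 2 methyl (3-deoxy-1,2:5,6-di-O-isopropylidene-α-D-ribo-hexofuranos-3-ylidene)acetate (E/Z mixture)
Conditions: Ph3P=CHCO2Me, CH2Cl2, rt
Reagents that add atoms: methyl (triphenylphosphoranylidene)acetate COC(=O)C=P(c1ccccc1)(c1ccccc1)c1ccccc1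
Why: Wittig olefination of the ketone by a stabilized ylide should give the exocyclic enoate, whose E/Z ratio is irrelevant because both isomers converge in step 2.

Step 2
Reactants: 2 exocyclic enoate
Product: 3 3-deoxy-3-C-(methoxycarbonylmethyl)-1,2:5,6-di-O-isopropylidene-α-D-allofuranose
Conditions: H2 (1 atm), Pd/C, EtOAc, rt
Reagents that add atoms: none
Why: Heterogeneous catalytic hydrogenation should add hydrogen from the convex β face of the cis-fused furanose–dioxolane bicycle (the 1,2-acetonide shields the α face), which puts the carboxymethyl branch α and cis to O2 and so sets C7.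

Step 3
Reactants: 3 allo-configured branched ester
Product: 4 Mannich ester (branch now CH(CH2NMe2)CO2Me)
Conditions: LDA, THF, −78 °C; then CH2=NMe2+ I−, −78 °C to rt
Reagents that add atoms: Eschenmoser's salt (N,N-dimethylmethyleneiminium iodide) C=[N+](C)C.[I-]
Why: Mannich aminomethylation of the lithium ester enolate with Eschenmoser's salt should install the latent exocyclic methylene (C13) as a base-stable CH2NMe2 group, the new C11 centre being destroyed later.

Step 4
Reactants: 4 Mannich ester
Product: 6 C9 aldehyde of the 1,2-O-isopropylidene furanose, via 5,6-diol 5 (not isolated)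
Conditions: H5IO6, EtOAc, rt; NaHCO3 work-up
Reagents that add atoms: none
Why: Periodic acid should hydrolyse the more labile terminal acetonide and cleave the liberated glycol in one flask (Malaprade oxidation), while the protonated amine and the ring-fused acetonide stay intact.

Step 5
Reactants: 6 C9 aldehyde
Product: 7 (8S,9S)-propargylic alcohol
Conditions: HC≡CMgBr, MgBr2·OEt2, CH2Cl2–THF, −78 °C to −20 °C
Reagents that add atoms: ethynylmagnesium bromide C#C[Mg]Br
Why: Grignard addition under Cram chelation control (magnesium bridging the aldehyde oxygen and the furanose ring oxygen O8) should bring the acetylide to the face next to H-8 and give the threo 9S carbinol.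

Step 6
Reactants: 7 propargylic alcohol
Product: 8 9-O-acetate
Conditions: Ac2O, pyridine, DMAP (cat.), CH2Cl2, 0 °C to rt
Reagents that add atoms: acetic anhydride CC(=O)OC(C)=O
Why: Acetylation of the only hydroxyl fixes the acetate on O9 while O8 is still tied up as the furanose ring oxygen, which differentiates the two later ester sites.

Step 7
Reactants: 8 9-O-acetate
Product: 10 dithioacetal cis-lactone bearing free 8-OH, via lactone lactol 9 (not isolated)
Conditions: TFA–H2O (9:1), 0 °C, evaporation from toluene; then EtSH, TFA, 0 °C to rt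
Reagents that add atoms: ethanethiol CCS
Why: Acidic acetonide hydrolysis should be followed by lactonization of the freed O6–H onto the cis-disposed ester on the rigid furanose (only O6 is free at that point), and acid-catalysed transthioacetalization should then open the hemiacetal to the acyclic dithioacetal without the basic conditions that would shift the acetate from O9 to O8.

Step 8
Reactants: 10 dithioacetal cis-lactone
Product: 11 8-O-TBS ether
Conditions: TBSOTf, 2,6-lutidine, CH2Cl2, −78 °C to 0 °C
Reagents that add atoms: tert-butyldimethylsilyl triflate CC(C)(C)[Si](C)(C)OS(=O)(=O)C(F)(F)F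
Why: Silyl ether formation at the single free hydroxyl should block O8 against acetyl migration and translactonization in the basic and acidic steps that follow.

Step 9
Reactants: 11 8-O-TBS dithioacetal
Product: 12 C5 aldehyde
Conditions: I2, NaHCO3, acetone–H2O, 0 °C
Reagents that add atoms: water O
Why: Iodine-promoted hydrolysis of the dithioacetal under bicarbonate buffering should unmask the aldehyde without epimerizing the α-acyloxy centre C6.

Step 10
Reactants: 12 C5 aldehyde
Product: 13 (Z)-iodoalkene (C5H=C4(I)CH3)
Conditions: EtPPh3I, n-BuLi, THF, 0 °C; I2, −78 °C; NaHMDS, −20 °C; then 12, −78 °C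
Reagents that add atoms: ethyltriphenylphosphonium iodide CC[P+](c1ccccc1)(c1ccccc1)c1ccccc1.[I-]; iodine II
Why: Stork–Zhao-type Wittig olefination with the α-iodoethylidene ylide should give the Z-configured 2-iodoalkene (C6 cis to iodine) through the kinetically preferred cis-oxaphosphetane.

Step 11
Reactants: 13 (Z)-iodoalkene
Product: 14 Z-trisubstituted alkene carrying the but-3-enyl chain on C4
Conditions: CH2=CHCH2CH2ZnBr, PdCl2(dppf) (cat.), THF, rt
Reagents that add atoms: but-3-enylzinc bromide C=CCC[Zn]Br
Why: Negishi sp2–sp3 cross-coupling should replace iodine by the butenyl chain with retention of alkene geometry, giving the Z-trisubstituted C4=C5 alkene that later becomes the cis-epoxide.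

Step 12
Reactants: 14 Z-alkene Mannich lactone
Product: 16 α-methylene lactone enyne, via ammonium iodide 15 (not isolated)
Conditions: MeI, THF, rt; then aq. NaHCO3, rt
Reagents that add atoms: none
Why: Quaternization and mild base-induced E1cB (Hofmann-type) elimination of trimethylamine should unveil the α-methylene lactone only after the last ylide and organometallic steps are past.

Step 13
Reactants: 16 α-methylene lactone enyne
Product: 17 seco triene with the C10 methyl acrylate
Conditions: Pd(OAc)2 (cat.), 2-(diphenylphosphino)pyridine, MsOH (cat.), CO, MeOH–CH2Cl2, 45 °C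
Reagents that add atoms: carbon monoxide [C-]#[O+]; methanol CO
Why: Palladium-catalysed Markovnikov hydromethoxycarbonylation of the terminal alkyne should give the 2-substituted acrylate regioselectively, because the pyridylphosphine-assisted protonation places hydrogen on the terminal carbon and the ester on C10.

Step 14
Reactants: 17 seco triene
Product: 18 (4R,5S)-epoxy triene
Conditions: ent-Shi ketone (L-fructose-derived, cat.), Oxone, K2CO3, Bu4NHSO4, MeCN–DMM–aq. borate buffer, 0 °C
Reagents that add atoms: Oxone (potassium peroxymonosulfate) [K+].[O-]S(=O)(=O)OO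
Why: Shi asymmetric epoxidation should attack only the electron-rich trisubstituted alkene, and the spiro transition state of the L-fructose-derived ketone should deliver oxygen to the face that gives 4R,5S while the Z geometry is translated stereospecifically into the cis-epoxide.

Step 15
Reactants: 18 (4R,5S)-epoxy triene
Product: 19 8-O-TBS macrocycle
Conditions: second-generation Hoveyda–Grubbs catalyst (cat.), toluene (high dilution), 80 °C
Reagents that add atoms: none
Why: Ring-closing olefin metathesis through ruthenacyclobutanes: the catalyst loads onto the unhindered terminal vinyl group, the resulting C1 alkylidene adds across the 1,1-disubstituted acrylate alkene at C10, and cycloreversion expels ethylene and leaves the C1=C10 bond. The closest known reaction types are ring-closing metathesis of Morita–Baylis–Hillman-type acrylates to trisubstituted cyclic enoates and metathesis closure of ten-membered germacranolide carbocycles that carry an α-methylene lactone. The ten-membered ring closes by intramolecular alkene–alkene metathesis with both alkene carbons endocyclic, helped by the turns that the cis-epoxide and the cis-lactone impose on the chain. No stereocentre is formed; the alkene geometry is controlled by ring strain (a trans double bond is disfavoured in a cyclodecene) and by the thermodynamic preference of a trisubstituted enoate for C2 trans to the ester, and both point to the required 1(10)E, ring-cis isomer. The step needs selectivity for the C10 acrylate over the lactone methylene and over intermolecular metathesis: closure onto C11 would give a strained bridgehead alkene in an eight-membered ring, the methacrylate is installed only afterwards, and high dilution suppresses oligomers.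

Step 16
Reactants: 19 8-O-TBS macrocycle
Product: 20 8-hydroxy macrocycle
Conditions: HF·pyridine, pyridine, THF, 0 °C to rt
Reagents that add atoms: none
Why: Pyridine-buffered fluoride desilylation should free the C8 hydroxyl without opening the epoxide or adding to the two Michael acceptors.

Step 17
Reactants: 20 8-hydroxy macrocycle
Product: 21 target (CNP0153978.6)
Conditions: methacrylic anhydride, Et3N, DMAP (cat.), CH2Cl2, 0 °C to rt
Reagents that add atoms: methacrylic anhydride C=C(C)C(=O)OC(=O)C(C)=C
Why: DMAP-catalysed acylation (Steglich-type acyl transfer) of the secondary alcohol with the anhydride should install the methacrylate under conditions too mild to move the neighbouring acetate.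

Compound list
1 | 1,2:5,6-di-O-isopropylidene-α-D-ribo-hexofuranos-3-ulose | CC1(C)O[C@@H]2C(=O)[C@@H]([C@H]3COC(C)(C)O3)O[C@@H]2O1 | starting material
2 | methyl (3-deoxy-1,2:5,6-di-O-isopropylidene-α-D-ribo-hexofuranos-3-ylidene)acetate, E/Z mixture | CC1(C)O[C@@H]2C(=CC(=O)OC)[C@@H]([C@H]3COC(C)(C)O3)O[C@@H]2O1 | intermediate
3 | 3-deoxy-3-C-(methoxycarbonylmethyl)-1,2:5,6-di-O-isopropylidene-α-D-allofuranose | CC1(C)O[C@@H]2[C@H](CC(=O)OC)[C@@H]([C@H]3COC(C)(C)O3)O[C@@H]2O1 | intermediate
4 | methyl 3-(dimethylamino)-2-(3-deoxy-1,2:5,6-di-O-isopropylidene-α-D-allofuranos-3-yl)propanoate, both C11 epimers | CC1(C)O[C@@H]2[C@H](C(CN(C)C)C(=O)OC)[C@@H]([C@H]3COC(C)(C)O3)O[C@@H]2O1 | intermediate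
5 | 5,6-diol of 4 (terminal acetonide removed) | CC1(C)O[C@@H]2[C@H](C(CN(C)C)C(=O)OC)[C@@H]([C@H](O)CO)O[C@@H]2O1 | intermediate
6 | methyl 3-(dimethylamino)-2-(3-deoxy-1,2-O-isopropylidene-α-D-ribo-pentodialdo-1,4-furanos-3-yl)propanoate (C9 aldehyde) | CC1(C)O[C@@H]2[C@H](C(CN(C)C)C(=O)OC)[C@@H](C=O)O[C@@H]2O1 | intermediate
7 | (8S,9S)-propargylic alcohol: furanose of 6 with CHO converted into (S)-CH(OH)C≡CH (L-talo type) | CC1(C)O[C@@H]2[C@H](C(CN(C)C)C(=O)OC)[C@@H]([C@@H](O)C#C)O[C@@H]2O1 | intermediate
8 | 9-O-acetate of 7 | CC1(C)O[C@@H]2[C@H](C(CN(C)C)C(=O)OC)[C@@H]([C@@H](OC(C)=O)C#C)O[C@@H]2O1 | intermediate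
9 | bicyclic lactone lactol: cis 6,12-lactone fused to the furanose, anomeric OH at C5 (anomer mixture) | OC1O[C@H]([C@@H](OC(C)=O)C#C)[C@H]2C(CN(C)C)C(=O)O[C@@H]12 | intermediate
10 | open-chain (6R,7R,8S,9S) cis-lactone: C5 diethyl dithioacetal, free 8-OH, 9-OAc, C10 ethynyl, 11-CH2NMe2 | O[C@H]([C@@H](OC(C)=O)C#C)[C@H]1C(CN(C)C)C(=O)O[C@H]1C(SCC)SCC | intermediate
11 | 8-O-tert-butyldimethylsilyl ether of 10 | CC(C)(C)[Si](C)(C)O[C@H]([C@@H](OC(C)=O)C#C)[C@H]1C(CN(C)C)C(=O)O[C@H]1C(SCC)SCC | intermediate
12 | C5 aldehyde (dithioacetal of 11 hydrolysed) | CC(C)(C)[Si](C)(C)O[C@H]([C@@H](OC(C)=O)C#C)[C@H]1C(CN(C)C)C(=O)O[C@H]1C=O | intermediate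
13 | (Z)-iodoalkene: C5H=C4(I)CH3 with C6 cis to iodine | CC(C)(C)[Si](C)(C)O[C@H]([C@@H](OC(C)=O)C#C)[C@H]1C(CN(C)C)C(=O)O[C@H]1/C=C(\I)C | intermediate
14 | (Z)-alkene: C5H=C4(CH3)CH2CH2CH=CH2 with C6 cis to the butenyl chain | CC(C)(C)[Si](C)(C)O[C@H]([C@@H](OC(C)=O)C#C)[C@H]1C(CN(C)C)C(=O)O[C@H]1/C=C(\CCC=C)C | intermediate
15 | trimethylammonium iodide of 14 | CC(C)(C)[Si](C)(C)O[C@H]([C@@H](OC(C)=O)C#C)[C@H]1C(C[N+](C)(C)C)C(=O)O[C@H]1/C=C(\CCC=C)C.[I-] | intermediate
16 | α-methylene cis-lactone enyne (8-OTBS, 9-OAc, C10 ethynyl) | CC(C)(C)[Si](C)(C)O[C@H]([C@@H](OC(C)=O)C#C)[C@H]1C(=C)C(=O)O[C@H]1/C=C(\CCC=C)C | intermediate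
17 | seco triene with C10(=CH2)CO2Me (Morita–Baylis–Hillman-type acetate) | CC(C)(C)[Si](C)(C)O[C@H]([C@@H](OC(C)=O)C(=C)C(=O)OC)[C@H]1C(=C)C(=O)O[C@H]1/C=C(\CCC=C)C | intermediate
18 | (4R,5S)-cis-epoxide of 17, metathesis precursor | CC(C)(C)[Si](C)(C)O[C@H]([C@@H](OC(C)=O)C(=C)C(=O)OC)[C@H]1C(=C)C(=O)O[C@H]1[C@@H]2O[C@]2(C)CCC=C | intermediate
19 | 8-O-TBS macrocycle: ten-membered ring with 1(10)E enoate, 4,5-cis-epoxide, 6,12-cis-lactone, 9-OAc | CC(C)(C)[Si](C)(C)O[C@H]1[C@H]2C(=C)C(=O)O[C@H]2[C@@H]2O[C@]2(C)CC/C=C(/C(=O)OC)[C@@H]1OC(C)=O | intermediate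
20 | 8-hydroxy macrocycle | O[C@H]1[C@H]2C(=C)C(=O)O[C@H]2[C@@H]2O[C@]2(C)CC/C=C(/C(=O)OC)[C@@H]1OC(C)=O | intermediate
21 | CNP0153978.6: (4R,5S,6R,7R,8S,9S,1(10)E) 8-O-methacryloyl-9-O-acetyl epoxy germacranolide methyl ester | C=C(C)C(=O)O[C@H]1[C@H]2C(=C)C(=O)O[C@H]2[C@@H]2O[C@]2(C)CC/C=C(/C(=O)OC)[C@@H]1OC(C)=O | target

Total step count: 17. Longest linear sequence: 17 steps (fully linear from 1).

Steps most likely to fail

Step 15 (ring-closing metathesis). The C1 ruthenium alkylidene may engage the hindered, electron-poor 1,1-disubstituted olefin too slowly, so that intermolecular metathesis through the terminal vinyl group and catalyst decay outrun ring closure. The fallback inverts the order of ring closure and desilylation. Compound 18 would first be desilylated with pyridine-buffered HF·pyridine to the free C8 alcohol, the seco epoxy triene alcohol F1. F1, in which the bulky silyl ether flanking the C9/C10 unit is gone, would then be cyclized by metathesis at high dilution. The product is 20, where the route is rejoined.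

Step 13 (hydromethoxycarbonylation). The propargylic acetate may ionize at palladium, the terminal alkene may isomerize or be esterified by the palladium hydride, or the acidic methanol may attack the silyl ether or lactone. The fallback builds the acrylate stepwise from 16. Molybdenum-catalysed α-selective hydrostannation (Bu3SnH, Mo(CO)3(CNtBu)3) would give the 2-(tributylstannyl)alkene F2. Iododestannylation with I2 would give the 2-iodoalkene F3. Palladium-catalysed methoxycarbonylation of this alkenyl iodide (Pd(PPh3)4, CO, MeOH, Et3N) would return to the route at 17.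

Step 5 (ethynylation). Facial selectivity may be poor because the chelate pathway competes with open Felkin–Anh addition and the amino ester side arm can sequester magnesium. The fallback replaces substrate control by catalyst control. The C9 epimer mixture of 7 would be oxidized with MnO2 to the ynone F4. F4 would be reduced by Noyori asymmetric transfer hydrogenation ((R,R)-RuCl(TsDPEN)(p-cymene), 2-propanol), in which the alkyne takes the place of the aryl group in the usual model. This should return the 9S carbinol 7.

Further compounds
F1 | step 15 | seco epoxy triene alcohol (18 without the silyl group) | O[C@H]([C@@H](OC(C)=O)C(=C)C(=O)OC)[C@H]1C(=C)C(=O)O[C@H]1[C@@H]2O[C@]2(C)CCC=C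
F2 | step 13 | 2-(tributylstannyl)alkene from 16 | CC(C)(C)[Si](C)(C)O[C@H]([C@@H](OC(C)=O)C(=C)[Sn](CCCC)(CCCC)CCCC)[C@H]1C(=C)C(=O)O[C@H]1/C=C(\CCC=C)C
F3 | step 13 | 2-iodoalkene from F2 | CC(C)(C)[Si](C)(C)O[C@H]([C@@H](OC(C)=O)C(I)=C)[C@H]1C(=C)C(=O)O[C@H]1/C=C(\CCC=C)C
F4 | step 5 | ynone from 7 | CC1(C)O[C@@H]2[C@H](C(CN(C)C)C(=O)OC)[C@@H](C(=O)C#C)O[C@@H]2O1
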